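**Retrosynthetic overview**
1. Target ⇐ hydrolysis of the C2–SMe vinylogous thioester ⇐ closure of the C1–C2 bond by intramolecular enolate addition–elimination (trione ring formed last).
2. Key late union (C5–C4 bond): Lewis-acid C-acylation joins fragment A (C18 silyl enol ether of the diprenyl-dimethylcyclohexanone) with fragment B (C12 acid chloride that already carries C2, C3, C4 and the benzoyl group).
3. Fragment A: enamine-catalysed Michael/aldol annulation of 5-methylhex-4-enal and methyl vinyl ketone forms the cyclohexenone ring first and sets C7; two copper-catalysed methyl additions around a Saegusa–Ito oxidation build C8; kinetic prenylation furnishes C5.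
4. Fragment B: aldol of benzaldehyde with tert-butyl acetate, oxidation, CS2/MeI ketene dithioacetal formation, ester cleavage, acid chloride.
5. Ring order: cyclohexanone ring (step 1), then trione ring (step 13); C5 and C1 follow from C7 by substrate control.

Assumption: 5-methylhex-4-enal is taken as a purchasable starting material.
Numbering and labels: in the bicycle, C1 is the CH bridgehead next to CMe2, C5 the prenylated bridgehead, C9 the bridging ketone. The centre set in step 1 is never touched again; its CIP label changes from S (3–8) to R (10–22) only because substituent priorities change.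
Steps 12 and 13 have no direct precedent on this system and are argued by analogy.

**Step 1**
Reactants: 1 5-methylhex-4-enal; 2 but-3-en-2-one
Product: 4 (4S)-4-(3-methylbut-2-en-1-yl)cyclohex-2-en-1-one, via keto aldehyde 3 (not isolated)
Conditions: (S)-2-(methoxydiphenylmethyl)pyrrolidine (5 mol %), ethyl 3,4-dihydroxybenzoate (20 mol %), neat, 4 °C; evaporate; then KOH (cat.), nBu4NOH (cat.), THF/Et2O/H2O, reflux
Reagents that add atoms: none
Why: Enamine-catalysed asymmetric Michael addition followed by intramolecular aldol condensation (Robinson-type annulation); the CPh2OMe group blocks one face of the E-enamine, so the enone adds to the other face and gives the (S) centre that becomes C7.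

**Step 2**
Reactants: 4 (4S)-4-(3-methylbut-2-en-1-yl)cyclohex-2-en-1-one
Product: 5 trimethyl{[(3S,4S)-3-methyl-4-(3-methylbut-2-en-1-yl)cyclohex-1-en-1-yl]oxy}silane
Conditions: MeMgBr, CuBr·SMe2 (10 mol %), Me3SiCl, THF, −78 °C
Reagents that add atoms: methylmagnesium bromide, C[Mg]Br; chlorotrimethylsilane, C[Si](C)(C)Cl
Why: Copper-catalysed conjugate addition with in situ O-silylation; methyl adds anti to the C4 side chain (3,4-trans), and this new centre is removed in step 3.

**Step 3**
Reactants: 5 trimethyl{[(3S,4S)-3-methyl-4-(3-methylbut-2-en-1-yl)cyclohex-1-en-1-yl]oxy}silane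
Product: 6 (4S)-3-methyl-4-(3-methylbut-2-en-1-yl)cyclohex-2-en-1-one
Conditions: Pd(OAc)2 (10 mol %), O2 (1 atm), DMSO, rt
Reagents that add atoms: none
Why: Saegusa–Ito oxidation of the regiodefined silyl enol ether gives only the 2,3-enone by β-hydride elimination from C3; the neutral conditions leave the γ-centre and the trisubstituted alkene alone.

**Step 4**
Reactants: 6 (4S)-3-methyl-4-(3-methylbut-2-en-1-yl)cyclohex-2-en-1-one
Product: 8 (4S)-3,3-dimethyl-4-(3-methylbut-2-en-1-yl)cyclohexan-1-one, via silyl enol ether 7 (not isolated)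
Conditions: MeMgBr, CuBr·SMe2 (10 mol %), Me3SiCl, HMPA, THF, −78 to −20 °C; then 0.5 M HCl, THF, 0 °C
Reagents that add atoms: methylmagnesium bromide, C[Mg]Br; chlorotrimethylsilane, C[Si](C)(C)Cl (silicon is carried only by 7)
Why: Silyl-chloride-accelerated copper-catalysed conjugate addition to the β,β-disubstituted enone makes the quaternary CMe2 carbon (no new stereocentre), and mild acid hydrolysis of the silyl enol ether gives the ketone.

**Step 5**
Reactants: 8 (4S)-3,3-dimethyl-4-(3-methylbut-2-en-1-yl)cyclohexan-1-one; 9 1-bromo-3-methylbut-2-ene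
Product: 10 (4R)-5,5-dimethyl-2,4-bis(3-methylbut-2-en-1-yl)cyclohexan-1-one (mixture of C2 epimers)
Conditions: LiN(iPr)2, THF, −78 °C; then 9, −78 to 0 °C
Reagents that add atoms: none
Why: Kinetic enolate alkylation: the amide base removes the proton at the unhindered CH2 and not at the neopentyl CH2 next to CMe2; the C2 configuration is irrelevant because it is erased in step 6.

**Step 6**
Reactants: 10 (4R)-5,5-dimethyl-2,4-bis(3-methylbut-2-en-1-yl)cyclohexan-1-one
Product: 11 {[(4R)-5,5-dimethyl-2,4-bis(3-methylbut-2-en-1-yl)cyclohex-1-en-1-yl]oxy}trimethylsilane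
Conditions: Me3SiCl, NaI, Et3N, MeCN, rt to 40 °C; pentane extraction, used crude
Reagents that add atoms: chlorotrimethylsilane, C[Si](C)(C)Cl
Why: Thermodynamic silyl enol ether formation (reversible silylation with Me3SiI made in the flask) favours the tetrasubstituted enol ether on the prenyl-bearing carbon.

**Step 7**
Reactants: 12 benzaldehyde; 13 tert-butyl acetate
Product: 14 tert-butyl 3-hydroxy-3-phenylpropanoate (racemic)
Conditions: LiN(iPr)2, THF, −78 °C, 13; then 12; AcOH quench
Reagents that add atoms: none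
Why: Aldol addition of the lithium ester enolate to the non-enolisable aldehyde; the carbinol centre is oxidised away in step 8.

**Step 8**
Reactants: 14 tert-butyl 3-hydroxy-3-phenylpropanoate
Product: 15 tert-butyl 3-oxo-3-phenylpropanoate
Conditions: Dess–Martin periodinane, CH2Cl2, rt
Reagents that add atoms: none
Why: Dess–Martin oxidation of the benzylic secondary alcohol gives the β-keto ester without over-oxidation or ester cleavage.

**Step 9**
Reactants: 15 tert-butyl 3-oxo-3-phenylpropanoate; 16 carbon disulfide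
Product: 17 tert-butyl 2-benzoyl-3,3-bis(methylsulfanyl)prop-2-enoate
Conditions: K2CO3 (2.2 equiv), DMF, 0 °C, 16; then MeI (2.2 equiv), rt
Reagents that add atoms: iodomethane, CI
Why: Ketene dithioacetal synthesis: the doubly deprotonated active methylene adds to CS2 and the dithiocarboxylate is S-methylated twice; the CS2 carbon becomes C2 of the target.

**Step 10**
Reactants: 17 tert-butyl 2-benzoyl-3,3-bis(methylsulfanyl)prop-2-enoate
Product: 18 2-benzoyl-3,3-bis(methylsulfanyl)prop-2-enoic acid
Conditions: CF3CO2H/CH2Cl2 (1:4), 0 °C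
Reagents that add atoms: none
Why: Acidolysis of the tert-butyl ester (loss of isobutene) frees the acid without a nucleophile that could attack the push–pull alkene; it is kept cold because C-protonation could trigger decarboxylation.

**Step 11**
Reactants: 18 2-benzoyl-3,3-bis(methylsulfanyl)prop-2-enoic acid
Product: 19 2-benzoyl-3,3-bis(methylsulfanyl)prop-2-enoyl chloride
Conditions: (COCl)2, DMF (cat.), CH2Cl2, 0 °C to rt; used crude
Reagents that add atoms: oxalyl chloride, ClC(=O)C(=O)Cl
Why: Acid chloride formation through the Vilsmeier-type chloroiminium intermediate under neutral conditions; there is no α-hydrogen, so no ketene can form.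

**Step 12**
Reactants: 11 {[(4R)-5,5-dimethyl-2,4-bis(3-methylbut-2-en-1-yl)cyclohex-1-en-1-yl]oxy}trimethylsilane; 19 2-benzoyl-3,3-bis(methylsulfanyl)prop-2-enoyl chloride
Product: 20 (2R,4R)-2-[2-benzoyl-3,3-bis(methylsulfanyl)prop-2-enoyl]-5,5-dimethyl-2,4-bis(3-methylbut-2-en-1-yl)cyclohexan-1-one
Conditions: ZnCl2 (20 mol %), CH2Cl2/Et2O, −20 °C to rt
Reagents that add atoms: none
Why: Lewis-acid-catalysed C-acylation of a silyl enol ether (Mukaiyama-type acylation) joins the two fragments; the acyl group enters axially on the face opposite the C4 side chain (chair-like transition state with that chain equatorial), which sets the quaternary centre with acyl trans to the C4 prenyl group.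

**Step 13**
Reactants: 20 (2R,4R)-2-[2-benzoyl-3,3-bis(methylsulfanyl)prop-2-enoyl]-5,5-dimethyl-2,4-bis(3-methylbut-2-en-1-yl)cyclohexan-1-one
Product: 21 (1S,5R,7R)-3-benzoyl-8,8-dimethyl-5,7-bis(3-methylbut-2-en-1-yl)-2-(methylsulfanyl)bicyclo[3.3.1]non-2-ene-4,9-dione
Conditions: LiN(SiMe3)2 (1.2 equiv), THF, −78 to 0 °C; AcOH quench
Reagents that add atoms: none
Why: Intramolecular conjugate addition–elimination (6-endo vinylic substitution) of the only possible ketone enolate on the ketene dithioacetal carbon, made irreversible by loss of methanethiolate; the new bridgehead can only form cis to the axial acyl arm, so C1 is fixed by C5.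

**Step 14**
Reactants: 21 (1S,5R,7R)-3-benzoyl-8,8-dimethyl-5,7-bis(3-methylbut-2-en-1-yl)-2-(methylsulfanyl)bicyclo[3.3.1]non-2-ene-4,9-dione
Product: 22 (1R,5R,7R)-3-benzoyl-2-hydroxy-8,8-dimethyl-5,7-bis(3-methylbut-2-en-1-yl)bicyclo[3.3.1]non-2-ene-4,9-dione
Conditions: LiOH, 1,4-dioxane/H2O, 90 °C; then 1 M HCl
Reagents that add atoms: lithium hydroxide, [Li+].[OH-]
Why: Addition–elimination hydrolysis of the vinylogous thioester, driven by formation of the stabilised triketone enolate that also protects against retro-Claisen cleavage; no stereocentre is involved.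

**Compound list**
1 | 5-methylhex-4-enal | CC(C)=CCCC=O | starting material
2 | but-3-en-2-one (methyl vinyl ketone) | CC(=O)C=C | starting material
3 | (2S)-2-(3-methylbut-2-en-1-yl)-5-oxohexanal | CC(C)=CC[C@@H](C=O)CCC(C)=O | intermediate
4 | (4S)-4-(3-methylbut-2-en-1-yl)cyclohex-2-en-1-one | CC(C)=CC[C@@H]1CCC(=O)C=C1 | intermediate
5 | trimethyl{[(3S,4S)-3-methyl-4-(3-methylbut-2-en-1-yl)cyclohex-1-en-1-yl]oxy}silane (3,4-trans) | CC(C)=CC[C@@H]1CCC(O[Si](C)(C)C)=C[C@H]1C | intermediate
6 | (4S)-3-methyl-4-(3-methylbut-2-en-1-yl)cyclohex-2-en-1-one | CC(C)=CC[C@@H]1CCC(=O)C=C1C | intermediate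
7 | {[(4S)-3,3-dimethyl-4-(3-methylbut-2-en-1-yl)cyclohex-1-en-1-yl]oxy}trimethylsilane | CC(C)=CC[C@@H]1CCC(O[Si](C)(C)C)=CC1(C)C | intermediate
8 | (4S)-3,3-dimethyl-4-(3-methylbut-2-en-1-yl)cyclohexan-1-one | CC(C)=CC[C@@H]1CCC(=O)CC1(C)C | intermediate
9 | 1-bromo-3-methylbut-2-ene (prenyl bromide) | CC(C)=CCBr | starting material
10 | (4R)-5,5-dimethyl-2,4-bis(3-methylbut-2-en-1-yl)cyclohexan-1-one (C2 epimers) | CC(C)=CC[C@@H]1CC(CC=C(C)C)C(=O)CC1(C)C | intermediate
11 | {[(4R)-5,5-dimethyl-2,4-bis(3-methylbut-2-en-1-yl)cyclohex-1-en-1-yl]oxy}trimethylsilane | CC(C)=CC[C@@H]1CC(CC=C(C)C)=C(O[Si](C)(C)C)CC1(C)C | intermediate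
12 | benzaldehyde | O=Cc1ccccc1 | starting material
13 | tert-butyl acetate | CC(=O)OC(C)(C)C | starting material
14 | tert-butyl 3-hydroxy-3-phenylpropanoate (racemic) | OC(CC(=O)OC(C)(C)C)c1ccccc1 | intermediate
15 | tert-butyl 3-oxo-3-phenylpropanoate | O=C(CC(=O)OC(C)(C)C)c1ccccc1 | intermediate
16 | carbon disulfide | S=C=S | starting material
17 | tert-butyl 2-benzoyl-3,3-bis(methylsulfanyl)prop-2-enoate | CSC(SC)=C(C(=O)c1ccccc1)C(=O)OC(C)(C)C | intermediate
18 | 2-benzoyl-3,3-bis(methylsulfanyl)prop-2-enoic acid | CSC(SC)=C(C(=O)c1ccccc1)C(O)=O | intermediate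
19 | 2-benzoyl-3,3-bis(methylsulfanyl)prop-2-enoyl chloride | CSC(SC)=C(C(=O)c1ccccc1)C(Cl)=O | intermediate
20 | (2R,4R)-2-[2-benzoyl-3,3-bis(methylsulfanyl)prop-2-enoyl]-5,5-dimethyl-2,4-bis(3-methylbut-2-en-1-yl)cyclohexan-1-one | CC(C)=CC[C@@H]1C[C@@](CC=C(C)C)(C(=O)C(C(=O)c2ccccc2)=C(SC)SC)C(=O)CC1(C)C | intermediate
21 | (1S,5R,7R)-3-benzoyl-8,8-dimethyl-5,7-bis(3-methylbut-2-en-1-yl)-2-(methylsulfanyl)bicyclo[3.3.1]non-2-ene-4,9-dione | CC(C)=CC[C@@H]1C[C@@]2(CC=C(C)C)C(=O)C(C(=O)c3ccccc3)=C(SC)[C@H](C2=O)C1(C)C | intermediate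
22 | (1R,5R,7R)-3-benzoyl-2-hydroxy-8,8-dimethyl-5,7-bis(3-methylbut-2-en-1-yl)bicyclo[3.3.1]non-2-ene-4,9-dione | CC(C)=CC[C@@H]1C[C@@]2(CC=C(C)C)C(=O)C(C(=O)c3ccccc3)=C(O)[C@H](C2=O)C1(C)C | target

**Step count**
Total: 14 steps (fragment A: steps 1–6; fragment B: steps 7–11; union and completion: steps 12–14).
Longest linear sequence: 9 steps (1–6, then 12–14), that is 9 of 14.

**Three steps most likely to fail**

Step 12 (C-acylation that forms the quaternary carbon with a hindered, conjugated acid chloride; O-acylation or attack at the dithioacetal carbon may compete). The fallback grows the side arm on the ring instead of bringing it in whole. It sets out from 11: acetyl chloride with ZnCl2 gives, with the same facial selectivity, the acetyl diketone (2S,4R)-2-acetyl-5,5-dimethyl-2,4-bis(3-methylbut-2-en-1-yl)cyclohexan-1-one F1. LiN(iPr)2 deprotonates its methyl ketone kinetically and the enolate adds to benzaldehyde 12, giving the aldol (2R,4R)-2-(3-hydroxy-3-phenylpropanoyl)-5,5-dimethyl-2,4-bis(3-methylbut-2-en-1-yl)cyclohexan-1-one F2. Dess–Martin oxidation then gives the triketone (2R,4R)-5,5-dimethyl-2,4-bis(3-methylbut-2-en-1-yl)-2-(3-oxo-3-phenylpropanoyl)cyclohexan-1-one F3. K2CO3, carbon disulfide 16 and MeI in DMF turn its active methylene into the ketene dithioacetal, which is 20, where the route is rejoined.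

Step 13 (the hindered enolate may close through oxygen to a pyranone, or add reversibly to the benzoyl carbonyl). The fallback removes the oxygen nucleophile by using a neutral silyl enol ether under Lewis-acid activation. It sets out from 20: Me3SiOTf and Et3N give the silyl enol ether {[(4R,6R)-6-[2-benzoyl-3,3-bis(methylsulfanyl)prop-2-enoyl]-3,3-dimethyl-4,6-bis(3-methylbut-2-en-1-yl)cyclohex-1-en-1-yl]oxy}trimethylsilane F4. TiCl4 in CH2Cl2 at −78 °C then triggers a Mukaiyama–Michael addition–elimination through carbon only, and the route is rejoined at 21.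

Step 6 (the tetrasubstituted silyl enol ether may form as a mixture with its regioisomer, which cannot be purified and would be acylated at the wrong carbon). The fallback uses a regioisomer that can be purified. It sets out from 10: the equilibrated potassium enolate (KH in slight deficit, THF, rt) is O-acetylated with Ac2O to give the enol acetate (4R)-5,5-dimethyl-2,4-bis(3-methylbut-2-en-1-yl)cyclohex-1-en-1-yl acetate F5, which survives chromatography and is taken on as a single regioisomer. Two equivalents of MeLi in DME cleave it to the lithium enolate regiospecifically, and Me3SiCl traps this as 11, where the route is rejoined.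

**Further compounds**
F1 | step 12 | (2S,4R)-2-acetyl-5,5-dimethyl-2,4-bis(3-methylbut-2-en-1-yl)cyclohexan-1-one | CC(C)=CC[C@@H]1C[C@@](CC=C(C)C)(C(C)=O)C(=O)CC1(C)C
F2 | step 12 | (2R,4R)-2-(3-hydroxy-3-phenylpropanoyl)-5,5-dimethyl-2,4-bis(3-methylbut-2-en-1-yl)cyclohexan-1-one (carbinol epimers) | CC(C)=CC[C@@H]1C[C@@](CC=C(C)C)(C(=O)CC(O)c2ccccc2)C(=O)CC1(C)C
F3 | step 12 | (2R,4R)-5,5-dimethyl-2,4-bis(3-methylbut-2-en-1-yl)-2-(3-oxo-3-phenylpropanoyl)cyclohexan-1-one | CC(C)=CC[C@@H]1C[C@@](CC=C(C)C)(C(=O)CC(=O)c2ccccc2)C(=O)CC1(C)C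
F4 | step 13 | {[(4R,6R)-6-[2-benzoyl-3,3-bis(methylsulfanyl)prop-2-enoyl]-3,3-dimethyl-4,6-bis(3-methylbut-2-en-1-yl)cyclohex-1-en-1-yl]oxy}trimethylsilane | CC(C)=CC[C@@H]1C[C@@](CC=C(C)C)(C(=O)C(C(=O)c2ccccc2)=C(SC)SC)C(O[Si](C)(C)C)=CC1(C)C
F5 | step 6 | (4R)-5,5-dimethyl-2,4-bis(3-methylbut-2-en-1-yl)cyclohex-1-en-1-yl acetate | CC(C)=CC[C@@H]1CC(CC=C(C)C)=C(OC(C)=O)CC1(C)C
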